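**Retrosynthetic overview**

1. The target is epicatechin-(4β→6)-epicatechin-(4β→8)-epicatechin-(4β→6)-epicatechin (units 1–4). All rings and all C2/C3 stereocentres are bought as (−)-epicatechin, so no ring is formed in the route; only three interflavan C–C bonds are made, each new C4 stereocentre relayed from C2/C3 of its own unit.
2. Last C–C disconnection: C4 (unit 1)–C6 (ring A of unit 2), made as a biomimetic flavan-4-yl cation/arene coupling of the fully halogen-capped monomer electrophile 7 with the protected trimer 11.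
3. Enabling feature: C4 of unit 1 is benzylic to the phloroglucinol-type ring A and conjugated with O1 (through C8a), 5-O and 7-O, so a C4 alkoxy group ionises to a quinone-methide-like cation. C6 of ring A of unit 2 lies between 5-O and 7-O and para to O1, and in 11 it is the only ring-A C–H, because C8 (unit 2), C6 (unit 3) and C8 (unit 4) carry bromine.
4. Trimer 11: the unit 3–unit 4 bond (4β→6) from 7 and the 8-bromo monomer 3; chemoselective removal of the temporary C8 iodine of unit 3; then 4β→8 coupling with the 8-bromo electrophile 4. Bond order: 3–4, then 2–3, then 1–2.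
5. One hydrogenolysis removes sixteen benzyl ethers and the four halogen caps (three Br, one I).

Key step: step 10

Assumption: units are numbered 1 to 4 from the upper extension unit to the terminal unit. "4β" means a C4 substituent trans to the C3 hydroxyl (2,3-cis-3,4-trans). "TBE" stands for a 5,7,3',4'-tetra-O-benzyl-(−)-epicatechin unit with (2R,3R) configuration and a free 3-hydroxyl. (−)-Epicatechin is taken as commercially available.

**Route**

Step 1
Reactants: 1 (−)-epicatechin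
Product: 2 5,7,3',4'-tetra-O-benzyl-(−)-epicatechin
Conditions: BnBr (4.4 equiv), K2CO3, DMF, 0 °C to rt
Reagents that add atoms: benzyl bromide, BrCc1ccccc1
Why: Williamson ether synthesis in which K2CO3 deprotonates only the four phenols and not the secondary 3-hydroxyl, and the mild anhydrous conditions should leave the bought C2 and C3 stereocentres unepimerised.

Step 2
Reactants: 2 5,7,3',4'-tetra-O-benzyl-(−)-epicatechin
Product: 3 8-bromo-5,7,3',4'-tetra-O-benzyl-(−)-epicatechin
Conditions: NBS (1.0 equiv), CH2Cl2, −20 °C to 0 °C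
Reagents that add atoms: N-bromosuccinimide, O=C1CCC(=O)N1Br
Why: Electrophilic aromatic bromination in which ring A (three oxygen donors) far outpaces ring B, C8 (flanked on one side only by the ring oxygen) is attacked in preference to C6, and the first bromine deactivates the ring against a second substitution.

Step 3
Reactants: 3 8-bromo-5,7,3',4'-tetra-O-benzyl-(−)-epicatechin
Product: 4 8-bromo-4β-(2-ethoxyethoxy)-5,7,3',4'-tetra-O-benzyl-(−)-epicatechin
Conditions: DDQ (2 equiv), 2-ethoxyethanol (5 equiv), CH2Cl2, rt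
Reagents that add atoms: 2-ethoxyethanol, CCOCCO
Why: DDQ benzylic oxidation (hydride abstraction from C4 to the ring-A-stabilised cation) with alcohol trapping, the alcohol adding to the face opposite the pseudo-axial C3 hydroxyl and the C2 aryl group so that C4 is set as 4β by substrate control.

Step 4
Reactants: 2 5,7,3',4'-tetra-O-benzyl-(−)-epicatechin
Product: 5 4β-(2-ethoxyethoxy)-5,7,3',4'-tetra-O-benzyl-(−)-epicatechin
Conditions: DDQ (2 equiv), 2-ethoxyethanol (5 equiv), CH2Cl2, rt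
Reagents that add atoms: 2-ethoxyethanol, CCOCCO
Why: The same DDQ benzylic oxidation/alcohol trapping as in step 3, with the 4β configuration again set by addition trans to the C3 hydroxyl.

Step 5
Reactants: 5 4β-(2-ethoxyethoxy)-5,7,3',4'-tetra-O-benzyl-(−)-epicatechin
Product: 6 8-iodo-4β-(2-ethoxyethoxy)-5,7,3',4'-tetra-O-benzyl-(−)-epicatechin
Conditions: NIS (1.05 equiv), DMF, 0 °C to rt, dark
Reagents that add atoms: N-iodosuccinimide, O=C1CCC(=O)N1I
Why: Electrophilic aromatic iodination at C8 (same site preference as in step 2) under acid-free conditions that the acid-labile 4-alkoxy group should tolerate.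

Step 6
Reactants: 6 8-iodo-4β-(2-ethoxyethoxy)-5,7,3',4'-tetra-O-benzyl-(−)-epicatechin
Product: 7 6-bromo-8-iodo-4β-(2-ethoxyethoxy)-5,7,3',4'-tetra-O-benzyl-(−)-epicatechin
Conditions: NBS (1.1 equiv), CH2Cl2, −20 °C to 0 °C, dark
Reagents that add atoms: N-bromosuccinimide, O=C1CCC(=O)N1Br
Why: Electrophilic aromatic bromination of the only remaining ring-A C–H (C6, ortho to 5-O and 7-O, para to O1), with low temperature and a single equivalent of NBS chosen to disfavour ipso attack at the C8–I bond.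

Step 7
Reactants: 7 6-bromo-8-iodo-4β-(2-ethoxyethoxy)-5,7,3',4'-tetra-O-benzyl-(−)-epicatechin; 3 8-bromo-5,7,3',4'-tetra-O-benzyl-(−)-epicatechin (3 equiv, excess recoverable)
Product: 8 [6-bromo-8-iodo-TBE]-(4β→6)-[8-bromo-TBE] dimer
Conditions: TMSOTf (0.3 equiv), 4 Å MS, CH2Cl2, −78 °C to −30 °C; Et3N quench
Reagents that add atoms: none
Why: Lewis-acid-catalysed SN1 Friedel–Crafts interflavan condensation in its halogen-capping variant for 4→6 bonds, in which C6 is the only ring-A C–H of 3 and 7 has none (so neither self-condensation nor chain growth is possible), and the arene adds to the cation trans to the C3 hydroxyl, setting C4 of the upper unit as 4β.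

Step 8
Reactants: 8 [6-bromo-8-iodo-TBE]-(4β→6)-[8-bromo-TBE] dimer
Product: 10 [6-bromo-TBE]-(4β→6)-[8-bromo-TBE] dimer (C8–H of the upper unit free), via C8-chloromagnesio dimer bis(chloromagnesium alkoxide) 9 (not isolated)
Conditions: i-PrMgCl·LiCl (3.3 equiv), THF, −40 °C to −15 °C; then 0.5 M HCl, 0 °C
Reagents that add atoms: none
Why: Iodine–magnesium exchange, which after deprotonation of the two hydroxyls should be far faster at the C–I bond than at the two electron-rich C–Br bonds, followed by protonation of the arylmagnesium to leave C8–H without touching any stereocentre.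

Step 9
Reactants: 10 [6-bromo-TBE]-(4β→6)-[8-bromo-TBE] dimer; 4 8-bromo-4β-(2-ethoxyethoxy)-5,7,3',4'-tetra-O-benzyl-(−)-epicatechin (1.2 equiv)
Product: 11 [8-bromo-TBE]-(4β→8)-[6-bromo-TBE]-(4β→6)-[8-bromo-TBE] trimer
Conditions: TMSOTf (0.3 equiv), 4 Å MS, CH2Cl2, −78 °C to −40 °C; Et3N quench
Reagents that add atoms: none
Why: Lewis-acid-catalysed Friedel–Crafts interflavan condensation with a C8-bromo-capped electrophile, in which C8 of the upper unit is the only ring-A C–H of 10 and is more accessible than the doubly flanked C6 of 4 (so cross-coupling should outrun self-condensation), and attack trans to the C3 hydroxyl sets C4 of unit 2 as 4β.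

Step 10
Reactants: 11 [8-bromo-TBE]-(4β→8)-[6-bromo-TBE]-(4β→6)-[8-bromo-TBE] trimer; 7 6-bromo-8-iodo-4β-(2-ethoxyethoxy)-5,7,3',4'-tetra-O-benzyl-(−)-epicatechin (2 equiv)
Product: 12 [6-bromo-8-iodo-TBE]-(4β→6)-[8-bromo-TBE]-(4β→8)-[6-bromo-TBE]-(4β→6)-[8-bromo-TBE] tetramer (hexadeca-O-benzyl, four free 3-hydroxyls)
Conditions: TMSOTf (0.5 equiv), 4 Å MS, CH2Cl2, −78 °C to −20 °C; Et3N quench
Reagents that add atoms: none
Why: TMSOTf ionises the 4β-(2-ethoxyethoxy) group of 7 to the flavan-4-yl cation, delocalised onto O1, 5-O and 7-O of ring A of unit 1 (a quinone-methide-type oxocarbenium ion), which C6 of ring A of unit 2 in 11 captures in an SN1 Friedel–Crafts alkylation before the C6 proton is lost. The closest known reaction type is the Lewis-acid-catalysed condensation of 4-alkoxyflavan-3-ol electrophiles with C8-halogen-capped flavan-3-ol nucleophiles to give 4→6 interflavan bonds, here applied to a trimeric nucleophile. No ring is closed; one C–C bond and one stereocentre are formed. The new stereocentre, C4 of unit 1, is controlled by the substrate: in the half-chair cation the C2 aryl group is pseudo-equatorial and the C3 hydroxyl pseudo-axial, and the arene adds to the opposite (β) face, trans to both, as in every epicatechin-derived extension. The step needs site selectivity for C6 of unit 2 and freedom from self-condensation and over-extension: C6 of unit 2 is the only ring-A C–H in 11 (ring B is far less nucleophilic) and 7 has no ring-A C–H at all, so it can be used in excess, while O-alkylation at the free 3-hydroxyls is reversible under the Lewis acid and should funnel to the C-alkylated product. The low temperature should keep the three acid-labile interflavan bonds already present from ionising.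

Step 11
Reactants: 12 protected, halogen-capped tetramer
Product: 13 epicatechin-(4β→6)-epicatechin-(4β→8)-epicatechin-(4β→6)-epicatechin (CNP0120618.1)
Conditions: H2 (1 atm), Pd(OH)2/C, Et3N (5 equiv), THF/MeOH/H2O, rt; filtration and lyophilisation under argon, size-exclusion chromatography
Reagents that add atoms: none
Why: Heterogeneous catalytic hydrogenolysis should cleave all sixteen benzyl aryl ethers and, with Et3N buffering the HBr and HI formed, the four aryl–halogen bonds, while the pyran C–O bonds, the interflavan C–C bonds and all twelve stereocentres stay untouched under these neutral conditions.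

**Compound list**

1 | (−)-epicatechin, (2R,3R)-2-(3,4-dihydroxyphenyl)chromane-3,5,7-triol | Oc1cc(O)c2c(c1)O[C@H](c1ccc(O)c(O)c1)[C@H](O)C2 | starting material

2 | 5,7,3',4'-tetra-O-benzyl-(−)-epicatechin (2R,3R; free 3-OH) | c1ccccc1COc1cc(OCc2ccccc2)c2c(c1)O[C@H](c1ccc(OCc3ccccc3)c(OCc3ccccc3)c1)[C@H](O)C2 | intermediate

3 | 8-bromo-5,7,3',4'-tetra-O-benzyl-(−)-epicatechin | c1ccccc1COc1cc(OCc2ccccc2)c2c(c1Br)O[C@H](c1ccc(OCc3ccccc3)c(OCc3ccccc3)c1)[C@H](O)C2 | intermediate

4 | 8-bromo-4β-(2-ethoxyethoxy)-5,7,3',4'-tetra-O-benzyl-(−)-epicatechin (2,3-cis-3,4-trans) | c1ccccc1COc1cc(OCc2ccccc2)c2c(c1Br)O[C@H](c1ccc(OCc3ccccc3)c(OCc3ccccc3)c1)[C@H](O)[C@H]2OCCOCC | intermediate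

5 | 4β-(2-ethoxyethoxy)-5,7,3',4'-tetra-O-benzyl-(−)-epicatechin | c1ccccc1COc1cc(OCc2ccccc2)c2c(c1)O[C@H](c1ccc(OCc3ccccc3)c(OCc3ccccc3)c1)[C@H](O)[C@H]2OCCOCC | intermediate

6 | 8-iodo-4β-(2-ethoxyethoxy)-5,7,3',4'-tetra-O-benzyl-(−)-epicatechin | c1ccccc1COc1cc(OCc2ccccc2)c2c(c1I)O[C@H](c1ccc(OCc3ccccc3)c(OCc3ccccc3)c1)[C@H](O)[C@H]2OCCOCC | intermediate

7 | 6-bromo-8-iodo-4β-(2-ethoxyethoxy)-5,7,3',4'-tetra-O-benzyl-(−)-epicatechin | c1ccccc1COc1c(Br)c(OCc2ccccc2)c2c(c1I)O[C@H](c1ccc(OCc3ccccc3)c(OCc3ccccc3)c1)[C@H](O)[C@H]2OCCOCC | intermediate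

8 | [6-bromo-8-iodo-TBE]-(4β→6)-[8-bromo-TBE] dimer | c1ccccc1COc1c(Br)c(OCc2ccccc2)c2c(c1I)O[C@H](c1ccc(OCc3ccccc3)c(OCc3ccccc3)c1)[C@H](O)[C@H]2c1c(OCc2ccccc2)c(Br)c2c(c1OCc1ccccc1)C[C@@H](O)[C@@H](c1ccc(OCc3ccccc3)c(OCc3ccccc3)c1)O2 | intermediate

9 | C8-chloromagnesio dimer bis(chloromagnesium alkoxide) (upper-unit C8–MgCl, both 3-O–MgCl) | c1ccccc1COc1c(Br)c(OCc2ccccc2)c2c(c1[Mg]Cl)O[C@H](c1ccc(OCc3ccccc3)c(OCc3ccccc3)c1)[C@H](O[Mg]Cl)[C@H]2c1c(OCc2ccccc2)c(Br)c2c(c1OCc1ccccc1)C[C@@H](O[Mg]Cl)[C@@H](c1ccc(OCc3ccccc3)c(OCc3ccccc3)c1)O2 | intermediate (not isolated)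

10 | [6-bromo-TBE]-(4β→6)-[8-bromo-TBE] dimer | c1ccccc1COc1c(Br)c(OCc2ccccc2)c2c(c1)O[C@H](c1ccc(OCc3ccccc3)c(OCc3ccccc3)c1)[C@H](O)[C@H]2c1c(OCc2ccccc2)c(Br)c2c(c1OCc1ccccc1)C[C@@H](O)[C@@H](c1ccc(OCc3ccccc3)c(OCc3ccccc3)c1)O2 | intermediate

11 | [8-bromo-TBE]-(4β→8)-[6-bromo-TBE]-(4β→6)-[8-bromo-TBE] trimer | c1ccccc1COc1cc(OCc2ccccc2)c2c(c1Br)O[C@H](c1ccc(OCc3ccccc3)c(OCc3ccccc3)c1)[C@H](O)[C@H]2c1c(OCc2ccccc2)c(Br)c(OCc2ccccc2)c2c1O[C@H](c1ccc(OCc3ccccc3)c(OCc3ccccc3)c1)[C@H](O)[C@H]2c1c(OCc2ccccc2)c(Br)c2c(c1OCc1ccccc1)C[C@@H](O)[C@@H](c1ccc(OCc3ccccc3)c(OCc3ccccc3)c1)O2 | intermediate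

12 | [6-bromo-8-iodo-TBE]-(4β→6)-[8-bromo-TBE]-(4β→8)-[6-bromo-TBE]-(4β→6)-[8-bromo-TBE] tetramer | c1ccccc1COc1c(Br)c(OCc2ccccc2)c2c(c1I)O[C@H](c1ccc(OCc3ccccc3)c(OCc3ccccc3)c1)[C@H](O)[C@H]2c1c(OCc2ccccc2)c(Br)c2c(c1OCc1ccccc1)[C@H](c1c(OCc3ccccc3)c(Br)c(OCc3ccccc3)c3c1O[C@H](c1ccc(OCc4ccccc4)c(OCc4ccccc4)c1)[C@H](O)[C@H]3c1c(OCc3ccccc3)c(Br)c3c(c1OCc1ccccc1)C[C@@H](O)[C@@H](c1ccc(OCc4ccccc4)c(OCc4ccccc4)c1)O3)[C@@H](O)[C@@H](c1ccc(OCc3ccccc3)c(OCc3ccccc3)c1)O2 | intermediate

13 | epicatechin-(4β→6)-epicatechin-(4β→8)-epicatechin-(4β→6)-epicatechin (CNP0120618.1) | Oc1cc(O)c2c(c1)O[C@H](c1ccc(O)c(O)c1)[C@H](O)[C@H]2c1c(O)cc2c(c1O)[C@H](c1c(O)cc(O)c3c1O[C@H](c1ccc(O)c(O)c1)[C@H](O)[C@H]3c1c(O)cc3c(c1O)C[C@@H](O)[C@@H](c1ccc(O)c(O)c1)O3)[C@@H](O)[C@@H](c1ccc(O)c(O)c1)O2 | target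

**Step count and risks**

Total step count: 11. Longest linear sequence: 9 steps (steps 1, 4, 5, 6, 7, 8, 9, 10, 11).

Steps most likely to fail:

1. Step 10 (key step). Capture of the hindered, dihalogenated cation by the crowded C6 position of the trimer may be slow. Elimination of the cation towards the flav-3-ene or 3-ketone, or acid-induced ionisation and scrambling of the existing interflavan bonds, could then outrun C–C bond formation. Fallback, setting out from 8 and 10 and coming back at 12: dimer 8, which already contains the unit 1–unit 2 connectivity, is oxidised with DDQ and 2-ethoxyethanol at the only ring-A benzylic CH2 (C4 of its lower unit) to give the fully capped dimeric electrophile [6-bromo-8-iodo-TBE]-(4β→6)-[8-bromo-4β-(2-ethoxyethoxy)-TBE] F1. TMSOTf-catalysed condensation of F1 with dimer 10, at C8 of the upper unit of 10 (its only ring-A C–H and the intrinsically more reactive, less hindered position), would close the central 4β→8 bond last and give 12 directly. The C4 (unit 1)–C6 (unit 2) bond is then made at the monomer stage, by the reaction of step 7.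

2. Step 7. C-alkylation at the doubly flanked C6 of 3 may be sluggish because the C6 bromine of 7 buttresses the 5-benzyloxy group against the cationic C4, leading to O-alkylation or elimination in place of the C–C bond. Fallback, setting out from 6 and 3 and coming back at 8: the mono-halogenated electrophile 6 is condensed (TMSOTf, CH2Cl2, low temperature) with a larger excess of 3 to give the dimer [8-iodo-TBE]-(4β→6)-[8-bromo-TBE] F2. The only ring-A C–H of F2 (C6 of the upper unit) is then brominated with NBS to give 8, so the second halogen cap is installed after the coupling and not before it.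

3. Step 9. Self-condensation of the singly capped electrophile 4 through its own free C6 may compete with attack by the bromine-deactivated C8 of dimer 10 and give oligomer mixtures. Fallback, setting out from 4 and 10 and coming back at 11: 4 is iodinated at C6 with NIS to the fully capped electrophile 8-bromo-6-iodo-4β-(2-ethoxyethoxy)-5,7,3',4'-tetra-O-benzyl-(−)-epicatechin F3. F3 is condensed with 10 (TMSOTf) to the trimer [8-bromo-6-iodo-TBE]-(4β→8)-[6-bromo-TBE]-(4β→6)-[8-bromo-TBE] F4. Chemoselective iodine–magnesium exchange with i-PrMgCl·LiCl gives the C6-chloromagnesio trimer tris(chloromagnesium alkoxide) F5 (not isolated), and protonation then gives 11.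

**Further compounds**

F1 | step 10 | [6-bromo-8-iodo-TBE]-(4β→6)-[8-bromo-4β-(2-ethoxyethoxy)-TBE] dimeric electrophile | c1ccccc1COc1c(Br)c(OCc2ccccc2)c2c(c1I)O[C@H](c1ccc(OCc3ccccc3)c(OCc3ccccc3)c1)[C@H](O)[C@H]2c1c(OCc2ccccc2)c(Br)c2c(c1OCc1ccccc1)[C@H](OCCOCC)[C@@H](O)[C@@H](c1ccc(OCc3ccccc3)c(OCc3ccccc3)c1)O2
F2 | step 7 | [8-iodo-TBE]-(4β→6)-[8-bromo-TBE] dimer | c1ccccc1COc1cc(OCc2ccccc2)c2c(c1I)O[C@H](c1ccc(OCc3ccccc3)c(OCc3ccccc3)c1)[C@H](O)[C@H]2c1c(OCc2ccccc2)c(Br)c2c(c1OCc1ccccc1)C[C@@H](O)[C@@H](c1ccc(OCc3ccccc3)c(OCc3ccccc3)c1)O2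
F3 | step 9 | 8-bromo-6-iodo-4β-(2-ethoxyethoxy)-5,7,3',4'-tetra-O-benzyl-(−)-epicatechin | c1ccccc1COc1c(I)c(OCc2ccccc2)c2c(c1Br)O[C@H](c1ccc(OCc3ccccc3)c(OCc3ccccc3)c1)[C@H](O)[C@H]2OCCOCC
F4 | step 9 | [8-bromo-6-iodo-TBE]-(4β→8)-[6-bromo-TBE]-(4β→6)-[8-bromo-TBE] trimer | c1ccccc1COc1c(I)c(OCc2ccccc2)c2c(c1Br)O[C@H](c1ccc(OCc3ccccc3)c(OCc3ccccc3)c1)[C@H](O)[C@H]2c1c(OCc2ccccc2)c(Br)c(OCc2ccccc2)c2c1O[C@H](c1ccc(OCc3ccccc3)c(OCc3ccccc3)c1)[C@H](O)[C@H]2c1c(OCc2ccccc2)c(Br)c2c(c1OCc1ccccc1)C[C@@H](O)[C@@H](c1ccc(OCc3ccccc3)c(OCc3ccccc3)c1)O2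
F5 | step 9 | C6-chloromagnesio trimer tris(chloromagnesium alkoxide) (unit 2 C6–MgCl, three 3-O–MgCl) | c1ccccc1COc1c([Mg]Cl)c(OCc2ccccc2)c2c(c1Br)O[C@H](c1ccc(OCc3ccccc3)c(OCc3ccccc3)c1)[C@H](O[Mg]Cl)[C@H]2c1c(OCc2ccccc2)c(Br)c(OCc2ccccc2)c2c1O[C@H](c1ccc(OCc3ccccc3)c(OCc3ccccc3)c1)[C@H](O[Mg]Cl)[C@H]2c1c(OCc2ccccc2)c(Br)c2c(c1OCc1ccccc1)C[C@@H](O[Mg]Cl)[C@@H](c1ccc(OCc3ccccc3)c(OCc3ccccc3)c1)O2
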